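**Plan**

- Retrosynthesis (coumarin numbering, chroman atoms primed): the lactone bond O1–C2 and the ring bond C4–C4a are cut together, giving 4-iodo-5-methoxyresorcinol and methyl 2-(5-methoxy-2,2-dimethylchroman-6-yl)acrylate.
- Enabling feature: in ring A, C4a sits between the methoxy-bearing C5 and the O1-bearing C8a and is para to the free C7 hydroxyl. The carbon of 5-methoxyresorcinol flanked by OMe and OH is that same carbon, so an iodine there fixes the whole ring A pattern and places a phenol next to the new bond.
- The acrylate is cut at its =CH2 group (formaldehyde) to the arylacetate, this by a 1,2-aryl shift to the 6'-acetylchroman, and the dihydropyran ring to 2,4-dihydroxyacetophenone and 3-methylbut-2-enal.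
- Forward: the dihydropyran ring of the chroman is made first (chromene annulation, hydrogenation), ring A is bought, and the pyranone ring closes last in a domino Heck coupling and lactonisation.
- Stereochemistry: the target has no stereocentre; only the alkene geometry of the Heck intermediate matters, and it is settled by equilibration toward the isomer that lactonises.

Key step: step 7

Assumption: without base, N-iodosuccinimide is taken to iodinate 5-methoxyresorcinol mainly at the carbon between the methoxy and a hydroxyl group (para to the other hydroxyl), the site that formylation of this phenol also prefers; any isomer iodinated between the two hydroxyls would be removed by chromatography.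

**Route**

Step 1
Reactants: 1 2,4-dihydroxyacetophenone; 2 3-methylbut-2-enal
Product: 4 1-(5-hydroxy-2,2-dimethyl-2H-chromen-6-yl)ethan-1-one, via ortho-quinone methide 3 (not isolated)
Conditions: pyridine, 140 °C (sealed vessel)
Reagents that add atoms: none
Why: Pyridine-mediated Knoevenagel-type condensation at C3 of the resorcinol ring (the carbon between the two oxygens) should give ortho-quinone methide 3, whose oxa-6π electrocyclisation through the free 4-oxygen closes the 2,2-dimethylpyran ring while the hydrogen-bonded 2-hydroxyl stays out of the reaction (chromene annulation of resorcinols with enals).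

Step 2
Reactants: 4 1-(5-hydroxy-2,2-dimethyl-2H-chromen-6-yl)ethan-1-one
Product: 5 1-(5-hydroxy-2,2-dimethylchroman-6-yl)ethan-1-one
Conditions: H2 (1 atm), 10% Pd/C, EtOAc, rt
Reagents that add atoms: none
Why: Catalytic hydrogenation should saturate the styrene-type C3=C4 bond of the chromene far faster than it reduces the aryl ketone, which is also deactivated by its hydrogen bond to the ortho hydroxyl.

Step 3
Reactants: 5 1-(5-hydroxy-2,2-dimethylchroman-6-yl)ethan-1-one
Product: 6 1-(5-methoxy-2,2-dimethylchroman-6-yl)ethan-1-one
Conditions: MeI, K2CO3, DMF, 50 °C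
Reagents that add atoms: iodomethane, CI
Why: Williamson O-methylation, in which carbonate in DMF breaks the intramolecular hydrogen bond of the ortho-hydroxy ketone and the phenoxide is alkylated by iodomethane.

Step 4
Reactants: 6 1-(5-methoxy-2,2-dimethylchroman-6-yl)ethan-1-one
Product: 9 methyl 2-(5-methoxy-2,2-dimethylchroman-6-yl)acetate, via dimethyl ketal 7 (not isolated), via trimethyl orthoester 8 (not isolated)
Conditions: PhI(OAc)2, H2SO4, HC(OMe)3, 60 °C; then H2O
Reagents that add atoms: trimethyl orthoformate, COC(OC)OC; water, O
Why: In acidic orthoformate the ketone is held as ketal 7, the trivalent iodine reagent attacks its α-carbon, the electron-rich aryl group shifts to that carbon as iodobenzene leaves, and orthoester 8 is hydrolysed to the ester on work-up (oxidative 1,2-aryl migration of aryl methyl ketones to arylacetates).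

Step 5
Reactants: 9 methyl 2-(5-methoxy-2,2-dimethylchroman-6-yl)acetate; 10 formaldehyde (charged as paraformaldehyde)
Product: 12 methyl 2-(5-methoxy-2,2-dimethylchroman-6-yl)acrylate, via hydroxymethyl ester 11 (not isolated)
Conditions: (CH2O)n, K2CO3, Bu4NI (cat.), toluene, 80 °C
Reagents that add atoms: none
Why: Under phase-transfer conditions the arylacetate enolate should add to formaldehyde to give aldol 11, and E1cB loss of water gives the α-methylene ester (aldol condensation, the standard entry to atropates).

Step 6
Reactants: 13 5-methoxyresorcinol
Product: 14 4-iodo-5-methoxybenzene-1,3-diol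
Conditions: NIS (1.0 equiv), MeCN, −30 °C to 0 °C, dark
Reagents that add atoms: N-iodosuccinimide, O=C1CCC(=O)N1I
Why: Electrophilic aromatic iodination, in which the neutral phenol should react para to one hydroxyl at the carbon between OMe and OH, while one equivalent of reagent at low temperature limits twofold iodination.

Step 7
Reactants: 14 4-iodo-5-methoxybenzene-1,3-diol; 12 methyl 2-(5-methoxy-2,2-dimethylchroman-6-yl)acrylate (1.5 equiv)
Product: 17 7-hydroxy-5-methoxy-3-(5-methoxy-2,2-dimethylchroman-6-yl)-2H-chromen-2-one, via E-diarylacrylate 15 (not isolated), via Z-diarylacrylate 16 (not isolated)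
Conditions: Pd(OAc)2 (10 mol %), Bu4NCl, NaHCO3, DMF, 100 °C, argon
Reagents that add atoms: none
Why: Zerovalent palladium formed in the flask from Pd(OAc)2 inserts into the C–I bond of 14, the arylpalladium adds across the 1,1-disubstituted alkene of 12 with the aryl group on the CH2 terminus and palladium on the tertiary α-carbon, and syn β-hydride elimination, possible only toward the new benzylic CH2, gives the 2,3-diarylacrylates 15 and 16 and so forms C4–C4a. The closest known reaction type is the Heck coupling of 2-iodophenols with acrylates and α-substituted acrylates that lactonises to coumarins in the same flask; the phosphine-free, chloride-stabilised Jeffery conditions are chosen because a small palladium centre best tolerates the two ortho substituents of the iodide. The pyranone ring closes by 6-exo-trig acyl substitution: in the Z isomer 16 the phenol next to the new bond attacks the ester carbonyl and expels methanol, forming O1–C2. The E isomer 15 should feed 16 because the ortho and para oxygens of ring A push electron density into the acrylate (quinone-methide resonance form) and lower the rotation barrier about the Cα=Cβ bond, with palladium hydride re-addition as a second path, so the irreversible lactonisation drains both isomers. No stereocentre is formed; the regiochemistry of ring A is fixed beforehand by the position of iodine, and only the hydroxyl flanking that position can reach the ester, the C7 hydroxyl being para to C4a, so no protecting group is needed. The selectivity required is carbopalladation over protodeiodination and over oxa-Michael addition of the phenols to 12, which the weak base NaHCO3, the excess of 12 and the reactive C–I bond are meant to secure.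

**Compound list**

1 | 2,4-dihydroxyacetophenone | CC(=O)c1ccc(O)cc1O | starting material
2 | 3-methylbut-2-enal | CC(C)=CC=O | starting material
3 | (2Z)-4-acetyl-3-hydroxy-2-(3-methylbut-2-en-1-ylidene)cyclohexa-3,5-dien-1-one (ortho-quinone methide, formed in the flask in step 1) | CC(=O)C1=C(O)C(=C/C=C(C)C)/C(=O)C=C1 | intermediate
4 | 1-(5-hydroxy-2,2-dimethyl-2H-chromen-6-yl)ethan-1-one | CC(=O)c1ccc2OC(C)(C)C=Cc2c1O | intermediate
5 | 1-(5-hydroxy-2,2-dimethylchroman-6-yl)ethan-1-one | CC(=O)c1ccc2OC(C)(C)CCc2c1O | intermediate
6 | 1-(5-methoxy-2,2-dimethylchroman-6-yl)ethan-1-one | CC(=O)c1ccc2OC(C)(C)CCc2c1OC | intermediate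
7 | 6-(1,1-dimethoxyethyl)-5-methoxy-2,2-dimethylchroman (dimethyl ketal, formed in the flask in step 4) | COC(C)(OC)c1ccc2OC(C)(C)CCc2c1OC | intermediate
8 | 5-methoxy-2,2-dimethyl-6-(2,2,2-trimethoxyethyl)chroman (trimethyl orthoester, formed in the flask in step 4) | COC(Cc1ccc2OC(C)(C)CCc2c1OC)(OC)OC | intermediate
9 | methyl 2-(5-methoxy-2,2-dimethylchroman-6-yl)acetate | COC(=O)Cc1ccc2OC(C)(C)CCc2c1OC | intermediate
10 | formaldehyde (used as paraformaldehyde) | C=O | starting material
11 | methyl 3-hydroxy-2-(5-methoxy-2,2-dimethylchroman-6-yl)propanoate (racemic, formed in the flask in step 5) | COC(=O)C(CO)c1ccc2OC(C)(C)CCc2c1OC | intermediate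
12 | methyl 2-(5-methoxy-2,2-dimethylchroman-6-yl)acrylate | COC(=O)C(=C)c1ccc2OC(C)(C)CCc2c1OC | intermediate
13 | 5-methoxyresorcinol (5-methoxybenzene-1,3-diol) | COc1cc(O)cc(O)c1 | starting material
14 | 4-iodo-5-methoxybenzene-1,3-diol | COc1cc(O)cc(O)c1I | intermediate
15 | methyl (E)-3-(2,4-dihydroxy-6-methoxyphenyl)-2-(5-methoxy-2,2-dimethylchroman-6-yl)acrylate (ester trans to ring A, formed in the flask in step 7) | COC(=O)/C(=C/c1c(O)cc(O)cc1OC)c1ccc2OC(C)(C)CCc2c1OC | intermediate
16 | methyl (Z)-3-(2,4-dihydroxy-6-methoxyphenyl)-2-(5-methoxy-2,2-dimethylchroman-6-yl)acrylate (ester cis to ring A, formed in the flask in step 7) | COC(=O)/C(=C\c1c(O)cc(O)cc1OC)c1ccc2OC(C)(C)CCc2c1OC | intermediate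
17 | 7-hydroxy-5-methoxy-3-(5-methoxy-2,2-dimethylchroman-6-yl)-2H-chromen-2-one | COc1c(-c2cc3c(OC)cc(O)cc3oc2=O)ccc2c1CCC(C)(C)O2 | target

**Step count**

Total: 7 steps. Longest linear sequence: 6 steps (steps 1, 2, 3, 4, 5 and 7); step 6 is a one-step side branch.

**Steps most likely to fail**

1. Step 7. Carbopalladation of the doubly ortho-substituted, electron-rich arylpalladium onto the 1,1-disubstituted alkene may be slow. Protodeiodination, oxa-Michael addition of the phenols to the acrylate or thermal oligomerisation of the acrylate could then take over, and the E-to-Z equilibration could stall before lactonisation. The fallback is a Perkin–Oglialoro condensation, which builds C3–C4 instead of C4–C4a; it sets out from ester 9 and phenol 13 and comes back at target 17. Saponification of 9 (LiOH, THF/H2O) should give 2-(5-methoxy-2,2-dimethylchroman-6-yl)acetic acid F1. Vilsmeier–Haack formylation of 13 (POCl3, DMF, then H2O) should give 2,4-dihydroxy-6-methoxybenzaldehyde F2. Heating F1 and F2 in Ac2O/Et3N at 110 °C should condense and lactonise them to 5-methoxy-3-(5-methoxy-2,2-dimethylchroman-6-yl)-2-oxo-2H-chromen-7-yl acetate F3, and K2CO3 in MeOH should cleave the acetate to give 17.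

2. Step 6. Iodination at the carbon between the two hydroxyls, or twofold iodination of the very electron-rich ring, may compete with attack at the wanted carbon. The fallback blocks the unwanted site sterically; it sets out from 13 and comes back at 14. Silylation of both hydroxyls (i-Pr3SiCl, imidazole, DMF) should give 1-methoxy-3,5-bis(triisopropylsilyloxy)benzene F4, in which the carbon between the two bulky silyloxy groups is shielded. NIS in CH2Cl2 at 0 °C should then iodinate next to the methoxy group to give 2-iodo-1-methoxy-3,5-bis(triisopropylsilyloxy)benzene F5, and Bu4NF/AcOH in THF should free both phenols to give 14.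

3. Step 4. The trivalent iodine reagent may oxidise the electron-rich arene or the benzylic C4' methylene instead of the ketal α-carbon, and the strong acid may open the tertiary chroman ether. The fallback avoids the rearrangement and the arylacetate; it sets out from ketone 6 and comes back at acrylate 12. Riley oxidation (SeO2, pyridine, 100 °C) should convert the acetyl group into 2-(5-methoxy-2,2-dimethylchroman-6-yl)-2-oxoacetic acid F6. MeI/K2CO3 in DMF should give methyl 2-(5-methoxy-2,2-dimethylchroman-6-yl)-2-oxoacetate F7, and Wittig methylenation of its keto group (Ph3PCH3Br, KOt-Bu, THF, 0 °C) should give 12.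

**Further compounds**

F1 | step 7 | 2-(5-methoxy-2,2-dimethylchroman-6-yl)acetic acid | OC(=O)Cc1ccc2OC(C)(C)CCc2c1OC
F2 | step 7 | 2,4-dihydroxy-6-methoxybenzaldehyde | COc1cc(O)cc(O)c1C=O
F3 | step 7 | 5-methoxy-3-(5-methoxy-2,2-dimethylchroman-6-yl)-2-oxo-2H-chromen-7-yl acetate | COc1c(-c2cc3c(OC)cc(OC(C)=O)cc3oc2=O)ccc2c1CCC(C)(C)O2
F4 | step 6 | 1-methoxy-3,5-bis(triisopropylsilyloxy)benzene | COc1cc(O[Si](C(C)C)(C(C)C)C(C)C)cc(O[Si](C(C)C)(C(C)C)C(C)C)c1
F5 | step 6 | 2-iodo-1-methoxy-3,5-bis(triisopropylsilyloxy)benzene | COc1cc(O[Si](C(C)C)(C(C)C)C(C)C)cc(O[Si](C(C)C)(C(C)C)C(C)C)c1I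
F6 | step 4 | 2-(5-methoxy-2,2-dimethylchroman-6-yl)-2-oxoacetic acid | OC(=O)C(=O)c1ccc2OC(C)(C)CCc2c1OC
F7 | step 4 | methyl 2-(5-methoxy-2,2-dimethylchroman-6-yl)-2-oxoacetate | COC(=O)C(=O)c1ccc2OC(C)(C)CCc2c1OC
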